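**Plan**

- Numbering: ring A = C1–C2–C3(=O)–C4(CH3)(C19H2OAc)–C5=C10; ring B = C5–C6(=O)–C7(OH)=C8(CH3)–C9(CH3)(C11H2–C12H2–C13(CH3)=C14H–C15H2OH)–C10.
- Enabling feature: ring B is a 4,4-disubstituted 2-hydroxycyclohexa-2,5-dienone, that is a catechol dearomatised at C9, the carbon para to the C6 oxygen. C1 is the benzylic carbon joined to C9 through C10, so an oxygen on C1 can deliver C11–C12 to C9.
- Cuts: C12–C13 (sp3–sp2 Negishi coupling); C9–C11 together with a temporary C1–O–C12 lactone (phenoxide para-alkylation, later reductive C1–O cleavage); C4–C19 (hydroxymethylation); C4–C5 (ketone α-arylation); C1–C10 (Heck reaction).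
- Forward: 2,3-dimethylphenol is built up to a hexasubstituted benzene carrying the C10 side chain, ring A closes at C4–C5, C19 is added, and C1 is oxidised, reduced and esterified with bromoacetyl bromide. The phenoxide then closes the lactone and creates the ring B dienone, the bridge is cut, and the C13–C15 unit is joined last.
- Stereochemistry: C4 from a catalytic asymmetric hydroxymethylation; temporary C3 from hydroxyl-directed reduction; temporary C1 from CBS reduction; C9 from C1 through the lactone tether; (E)-C13=C14 from syn-hydrozirconation and stereoretentive coupling.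

Key step: step 15

Assumption: the facial sense of the scandium–bipyridine catalyst on this benzylic silyl enol ether cannot be predicted with certainty; the ligand is defined as the enantiomer that gives the (S)-ketone 14.

**Route**

Step 1
Reactants: 1 2,3-dimethylphenol
Product: 2 1-(methoxymethoxy)-2,3-dimethylbenzene
Conditions: MOMCl, i-Pr2NEt, CH2Cl2, 0 °C → rt
Reagents that add atoms: chloromethyl methyl ether, COCCl
Why: Williamson-type O-alkylation gives the MOM ether, which later directs the ortho-metalation and caps the future C7 oxygen until the last step.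

Step 2
Reactants: 2 1-(methoxymethoxy)-2,3-dimethylbenzene
Product: 5 2-(methoxymethoxy)-3,4-dimethylphenol, via aryllithium 3 (not isolated), via dimethyl arylboronate 4 (not isolated)
Conditions: n-BuLi, TMEDA, Et2O, 0 °C → rt; B(OMe)3, −78 °C → rt; 30% H2O2, 0 °C → rt
Reagents that add atoms: hydrogen peroxide, OO (phenol oxygen); n-butyllithium, [Li]CCCC, and trimethyl borate, COB(OC)OC (atoms in intermediates 3 and 4 only)
Why: Directed ortho-metalation removes the only ring hydrogen ortho to the OMOM group, and borylation followed by peroxide oxidation turns that carbon into the future C6 phenol.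

Step 3
Reactants: 5 2-(methoxymethoxy)-3,4-dimethylphenol
Product: 6 6-bromo-2-(methoxymethoxy)-3,4-dimethylphenol
Conditions: NBS, i-Pr2NH (10 mol%), CH2Cl2, 0 °C
Reagents that add atoms: N-bromosuccinimide, O=C1CCC(=O)N1Br
Why: Amine-catalysed electrophilic bromination of a para-blocked phenol is ortho-selective, so bromine should enter the free position next to the hydroxyl (future C5).

Step 4
Reactants: 6 6-bromo-2-(methoxymethoxy)-3,4-dimethylphenol
Product: 7 tert-butyl[6-bromo-2-(methoxymethoxy)-3,4-dimethylphenoxy]dimethylsilane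
Conditions: TBSCl, imidazole, DMF, 40 °C
Reagents that add atoms: tert-butyldimethylsilyl chloride, CC(C)(C)[Si](C)(C)Cl
Why: Standard silylation of a phenol; the aryl silyl ether should survive the following steps and is the fluoride-labile trigger of step 15.

Step 5
Reactants: 7 tert-butyl[6-bromo-2-(methoxymethoxy)-3,4-dimethylphenoxy]dimethylsilane
Product: 8 tert-butyl[6-bromo-5-iodo-2-(methoxymethoxy)-3,4-dimethylphenoxy]dimethylsilane
Conditions: NIS, CF3CO2H (5 mol%), MeCN, 0 °C → rt
Reagents that add atoms: N-iodosuccinimide, O=C1CCC(=O)N1I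
Why: Electrophilic aromatic iodination at the single remaining ring hydrogen, which is para to the OMOM group (future C10), so no regiochemical choice exists.

Step 6
Reactants: 8 tert-butyl[6-bromo-5-iodo-2-(methoxymethoxy)-3,4-dimethylphenoxy]dimethylsilane; 9 pent-1-en-3-ol
Product: 10 1-{2-bromo-3-[(tert-butyldimethylsilyl)oxy]-4-(methoxymethoxy)-5,6-dimethylphenyl}pentan-3-one
Conditions: Pd(OAc)2 (5 mol%), n-Bu4NCl, NaHCO3, DMF, 50 °C
Reagents that add atoms: pent-1-en-3-ol 9, CCC(O)C=C
Why: Heck reaction of an allylic alcohol: zerovalent palladium inserts into C–I in preference to C–Br, and β-hydride elimination toward the carbinol gives the enol and hence the saturated ketone C1H2–C2H2–C3(=O)–C4H2–CH3 on C10.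

Step 7
Reactants: 10 1-{2-bromo-3-[(tert-butyldimethylsilyl)oxy]-4-(methoxymethoxy)-5,6-dimethylphenyl}pentan-3-one
Product: 11 rac-8-[(tert-butyldimethylsilyl)oxy]-7-(methoxymethoxy)-1,5,6-trimethyl-3,4-dihydronaphthalen-2(1H)-one
Conditions: Pd2(dba)3 (2.5 mol%), Xantphos (6 mol%), K3PO4, toluene, 90 °C
Reagents that add atoms: none
Why: Palladium-catalysed intramolecular α-arylation of the ketone enolate forms C4–C5 and ring A, because only the ethyl-side α-carbon can reach C5 through a six-membered ring (the other would give a four-membered ring); C4 is racemic and is flattened in the next step.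

Step 8
Reactants: 11 rac-8-[(tert-butyldimethylsilyl)oxy]-7-(methoxymethoxy)-1,5,6-trimethyl-3,4-dihydronaphthalen-2(1H)-one
Product: 13 8-[(tert-butyldimethylsilyl)oxy]-7-(methoxymethoxy)-1,5,6-trimethyl-2-[(trimethylsilyl)oxy]-3,4-dihydronaphthalene, via sodium enolate 12 (not isolated)
Conditions: NaH, THF, 0 °C → rt; TMSCl, 0 °C
Reagents that add atoms: chlorotrimethylsilane, C[Si](C)(C)Cl; sodium hydride, [Na+].[H-] (sodium in intermediate 12 only)
Why: Thermodynamic enolisation gives the far more stabilised aryl-conjugated C3=C4 enolate, and O-silylation fixes it as the tetrasubstituted silyl enol ether.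

Step 9
Reactants: 13 8-[(tert-butyldimethylsilyl)oxy]-7-(methoxymethoxy)-1,5,6-trimethyl-2-[(trimethylsilyl)oxy]-3,4-dihydronaphthalene
Product: 14 (S)-8-[(tert-butyldimethylsilyl)oxy]-1-(hydroxymethyl)-7-(methoxymethoxy)-1,5,6-trimethyl-3,4-dihydronaphthalen-2(1H)-one
Conditions: Sc(OTf)3 (10 mol%), C2-symmetric 6,6'-bis(1-hydroxy-2,2-dimethylpropyl)-2,2'-bipyridine (12 mol%, whichever enantiomer leads to (S)-14), aq. HCHO, DME/H2O (9:1), −20 °C
Reagents that add atoms: formaldehyde, C=O
Why: Catalytic asymmetric Mukaiyama aldol (hydroxymethylation) in aqueous medium forms C4–C19, the chiral scandium–bipyridine complex shielding one face of the planar enol ether so that the quaternary centre C4 is set by the catalyst.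

Step 10
Reactants: 14 (S)-8-[(tert-butyldimethylsilyl)oxy]-1-(hydroxymethyl)-7-(methoxymethoxy)-1,5,6-trimethyl-3,4-dihydronaphthalen-2(1H)-one
Product: 15 (1S,2R)-8-[(tert-butyldimethylsilyl)oxy]-1-(hydroxymethyl)-7-(methoxymethoxy)-1,5,6-trimethyl-1,2,3,4-tetrahydronaphthalen-2-ol
Conditions: Me4NBH(OAc)3, MeCN/AcOH (1:1), −30 → −20 °C
Reagents that add atoms: none
Why: Evans–Saksena hydroxyl-directed reduction: the borohydride bound to the C19 oxygen delivers hydride to the C19 face of the C3 carbonyl, so the new C3 hydroxyl should end trans to C19 (3R).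

Step 11
Reactants: 15 (1S,2R)-8-[(tert-butyldimethylsilyl)oxy]-1-(hydroxymethyl)-7-(methoxymethoxy)-1,5,6-trimethyl-1,2,3,4-tetrahydronaphthalen-2-ol
Product: 17 {(1S,2R)-8-[(tert-butyldimethylsilyl)oxy]-7-(methoxymethoxy)-1,5,6-trimethyl-2-[(triethylsilyl)oxy]-1,2,3,4-tetrahydronaphthalen-1-yl}methyl acetate, via C19 monoacetate 16 (not isolated)
Conditions: AcCl (1.05 equiv), 2,4,6-collidine, CH2Cl2, −78 °C; then TESOTf, −78 → 0 °C
Reagents that add atoms: acetyl chloride, CC(Cl)=O; triethylsilyl trifluoromethanesulfonate, CC[Si](CC)(CC)OS(=O)(=O)C(F)(F)F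
Why: Chemoselective low-temperature acylation of the primary alcohol installs the final C19 acetate, and the more reactive silyl triflate then protects the hindered secondary C3 hydroxyl in the same flask.

Step 12
Reactants: 17 {(1S,2R)-8-[(tert-butyldimethylsilyl)oxy]-7-(methoxymethoxy)-1,5,6-trimethyl-2-[(triethylsilyl)oxy]-1,2,3,4-tetrahydronaphthalen-1-yl}methyl acetate
Product: 18 {(1S,2R)-8-[(tert-butyldimethylsilyl)oxy]-7-(methoxymethoxy)-1,5,6-trimethyl-4-oxo-2-[(triethylsilyl)oxy]-1,2,3,4-tetrahydronaphthalen-1-yl}methyl acetate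
Conditions: Rh2(cap)4 (1 mol%), t-BuOOH (70% aq.), NaHCO3 (cat.), 1,2-dichloroethane, 40 °C
Reagents that add atoms: tert-butyl hydroperoxide, CC(C)(C)OO
Why: Radical benzylic C–H oxidation by tert-butylperoxyl radicals should attack the ring methylene C1, which is secondary and para to the OMOM group, in preference to the two aryl methyl groups.

Step 13
Reactants: 18 {(1S,2R)-8-[(tert-butyldimethylsilyl)oxy]-7-(methoxymethoxy)-1,5,6-trimethyl-4-oxo-2-[(triethylsilyl)oxy]-1,2,3,4-tetrahydronaphthalen-1-yl}methyl acetate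
Product: 19 {(1S,2R,4S)-8-[(tert-butyldimethylsilyl)oxy]-4-hydroxy-7-(methoxymethoxy)-1,5,6-trimethyl-2-[(triethylsilyl)oxy]-1,2,3,4-tetrahydronaphthalen-1-yl}methyl acetate
Conditions: (R)-2-methyl-CBS-oxazaborolidine (0.2 equiv), BH3·SMe2, THF, −20 °C
Reagents that add atoms: none
Why: Corey–Bakshi–Shibata reduction of an aryl alkyl ketone, where the (R)-oxazaborolidine places the aryl group as the large substituent and should give the (S)-carbinol at C1 (hydroxyl cis to the C3 silyl ether, trans to C19) under reagent control.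

Step 14
Reactants: 19 {(1S,2R,4S)-8-[(tert-butyldimethylsilyl)oxy]-4-hydroxy-7-(methoxymethoxy)-1,5,6-trimethyl-2-[(triethylsilyl)oxy]-1,2,3,4-tetrahydronaphthalen-1-yl}methyl acetate; 20 bromoacetyl bromide
Product: 21 {(1S,2R,4S)-4-(2-bromoacetoxy)-8-[(tert-butyldimethylsilyl)oxy]-7-(methoxymethoxy)-1,5,6-trimethyl-2-[(triethylsilyl)oxy]-1,2,3,4-tetrahydronaphthalen-1-yl}methyl acetate
Conditions: BrCH2COBr, pyridine, CH2Cl2, −40 → 0 °C
Reagents that add atoms: bromoacetyl bromide 20, BrCC(Br)=O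
Why: O-acylation of the secondary benzylic alcohol by an acid bromide under basic conditions attaches the C11–C12 tether without breaking the C1–O bond, so the C1 configuration is kept.

Step 15
Reactants: 21 {(1S,2R,4S)-4-(2-bromoacetoxy)-8-[(tert-butyldimethylsilyl)oxy]-7-(methoxymethoxy)-1,5,6-trimethyl-2-[(triethylsilyl)oxy]-1,2,3,4-tetrahydronaphthalen-1-yl}methyl acetate
Product: 23 (1S,3R,4S,9S)-lactone dienone: ring B 7-(methoxymethoxy)-8,9-dimethylcyclohexa-2,5-dien-6-one bridged from C9 to C1 by the δ-lactone C9–C11H2–C12(=O)–O–C1; ring A keeps C3 OSiEt3 plus C4 CH3/CH2OAc, via cesium phenoxide 22 (not isolated)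
Conditions: CsF (3 equiv), DMF (0.005 M), 0 °C → rt
Reagents that add atoms: cesium fluoride, [Cs+].[F-] (cesium in intermediate 22 only)
Why: Proposed new method: fluoride removes the aryl silyl group and the cesium phenoxide 22, whose charge is delocalised to the para carbon C9, displaces bromide from the tethered CH2Br by intramolecular SN2 attack, forming C9–C11 and turning ring B into the 7-alkoxycyclohexa-2,5-dien-6-one; the closest known reaction type is the intramolecular para-alkylative dearomatisation of phenoxides by tethered alkyl halides or sulfonates, extended here to an α-bromo ester tether and a methyl-bearing para carbon. The six-membered lactone (C9, C11, C12, O, C1, C10) closes in the 6-exo-tet mode. The new stereocentre C9 is controlled by the C1 carbinol, because the three-atom O–C(=O)–CH2 tether can only reach the face of C9 on which the C1 oxygen lies, so C11 enters cis to C1–O and the methyl group ends on the C19 face (9S). The step needs C-alkylation at C9 rather than at oxygen, at C5 or between molecules: O-alkylation would require an eight-membered ring, the C7 oxygen is capped as its MOM ether so no second phenoxide can arise, attack at the other activated carbon C5 would give a bridged bicyclo[3.3.1] lactone with adjacent quaternary carbons, and high dilution suppresses intermolecular O-alkylation. The bromoacetate is chosen because α-halo esters are among the fastest SN2 electrophiles, which should offset the cost of the s-cis ester rotamer needed for closure.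

Step 16
Reactants: 23 (1S,3R,4S,9S)-lactone dienone
Product: 24 [(1S,2R,5S)-1-(acetoxymethyl)-7-(methoxymethoxy)-1,5,6-trimethyl-8-oxo-2-[(triethylsilyl)oxy]-1,2,3,4,5,8-hexahydronaphthalen-5-yl]acetic acid
Conditions: SmI2 (2.5 equiv), MeOH (5 equiv), THF, −78 °C; aq. HCl work-up
Reagents that add atoms: none
Why: SmI2 reduction of a vinylogous α-acyloxy ketone: electron transfer to the C6 dienone expels the C1 carboxylate (γ to the carbonyl through C5=C10), a second electron gives the extended samarium enolate, and protonation at C1 restores the cross-conjugated dienone while freeing the C12 acid and leaving C9 untouched.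

Step 17
Reactants: 24 [(1S,2R,5S)-1-(acetoxymethyl)-7-(methoxymethoxy)-1,5,6-trimethyl-8-oxo-2-[(triethylsilyl)oxy]-1,2,3,4,5,8-hexahydronaphthalen-5-yl]acetic acid
Product: 25 [(1S,2R,5S)-5-(2-hydroxyethyl)-7-(methoxymethoxy)-1,5,6-trimethyl-8-oxo-2-[(triethylsilyl)oxy]-1,2,3,4,5,8-hexahydronaphthalen-1-yl]methyl acetate
Conditions: BH3·THF (1.5 equiv), THF, −10 → 0 °C
Reagents that add atoms: none
Why: Chemoselective borane reduction of a carboxylic acid through its acyloxyborane, which should be faster than attack on the acetate or on the hindered, cross-conjugated C6 ketone.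

Step 18
Reactants: 25 [(1S,2R,5S)-5-(2-hydroxyethyl)-7-(methoxymethoxy)-1,5,6-trimethyl-8-oxo-2-[(triethylsilyl)oxy]-1,2,3,4,5,8-hexahydronaphthalen-1-yl]methyl acetate
Product: 26 [(1S,2R,5S)-5-(2-iodoethyl)-7-(methoxymethoxy)-1,5,6-trimethyl-8-oxo-2-[(triethylsilyl)oxy]-1,2,3,4,5,8-hexahydronaphthalen-1-yl]methyl acetate
Conditions: PPh3, I2, imidazole, CH2Cl2, 0 °C → rt
Reagents that add atoms: iodine, II
Why: Appel-type iodination, in which iodide displaces the alkoxyphosphonium of the primary C12 alcohol by SN2.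

Step 19
Reactants: 26 [(1S,2R,5S)-5-(2-iodoethyl)-7-(methoxymethoxy)-1,5,6-trimethyl-8-oxo-2-[(triethylsilyl)oxy]-1,2,3,4,5,8-hexahydronaphthalen-1-yl]methyl acetate
Product: 27 [(1S,2R,5S)-2-hydroxy-5-(2-iodoethyl)-7-(methoxymethoxy)-1,5,6-trimethyl-8-oxo-1,2,3,4,5,8-hexahydronaphthalen-1-yl]methyl acetate
Conditions: HF·pyridine, pyridine, THF, 0 °C → rt
Reagents that add atoms: none
Why: Buffered fluoride cleavage of the triethylsilyl ether, under conditions that should leave the MOM enol ether, the acetate and the alkyl iodide intact and be too acidic for acetyl migration.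

Step 20
Reactants: 27 [(1S,2R,5S)-2-hydroxy-5-(2-iodoethyl)-7-(methoxymethoxy)-1,5,6-trimethyl-8-oxo-1,2,3,4,5,8-hexahydronaphthalen-1-yl]methyl acetate
Product: 28 [(1S,5S)-5-(2-iodoethyl)-7-(methoxymethoxy)-1,5,6-trimethyl-2,8-dioxo-1,2,3,4,5,8-hexahydronaphthalen-1-yl]methyl acetate
Conditions: Dess–Martin periodinane, pyridine, CH2Cl2, 0 °C → rt
Reagents that add atoms: none
Why: Dess–Martin oxidation of the secondary alcohol gives the C3 ketone; C4 is quaternary, so the β-acetoxy ketone can neither eliminate nor epimerise.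

Step 21
Reactants: 29 but-2-yn-1-ol
Product: 30 1-(methoxymethoxy)but-2-yne
Conditions: MOMCl, i-Pr2NEt, CH2Cl2, 0 °C → rt
Reagents that add atoms: chloromethyl methyl ether, COCCl
Why: MOM ether formation on the primary propargylic alcohol, chosen so that both MOM groups of the final intermediate fall in one operation.

Step 22
Reactants: 30 1-(methoxymethoxy)but-2-yne
Product: 32 (E)-3-iodo-1-(methoxymethoxy)but-2-ene, via alkenylzirconocene chloride 31 (not isolated)
Conditions: Cp2Zr(H)Cl (2 equiv), THF, rt → 40 °C; I2, 0 °C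
Reagents that add atoms: iodine, II; Cp2Zr(H)Cl, [H][Zr](Cl)(C1C=CC=C1)C1C=CC=C1 (zirconium in intermediate 31 only)
Why: Hydrozirconation–iodination: syn addition of Zr–H with equilibration places zirconium on the methyl-bearing alkyne carbon, and iodinolysis with retention gives the alkenyl iodide with iodine trans to the CH2O group.

Step 23
Reactants: 28 [(1S,5S)-5-(2-iodoethyl)-7-(methoxymethoxy)-1,5,6-trimethyl-2,8-dioxo-1,2,3,4,5,8-hexahydronaphthalen-1-yl]methyl acetate; 32 (E)-3-iodo-1-(methoxymethoxy)but-2-ene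
Product: 34 [(1S,5S)-7-(methoxymethoxy)-5-[(3E)-5-(methoxymethoxy)-3-methylpent-3-en-1-yl]-1,5,6-trimethyl-2,8-dioxo-1,2,3,4,5,8-hexahydronaphthalen-1-yl]methyl acetate, via alkylzinc iodide 33 (not isolated)
Conditions: Zn dust (TMSCl/1,2-dibromoethane-activated), LiCl, THF, 35 °C; then 32, Pd2(dba)3 (2.5 mol%), SPhos (10 mol%), THF, rt → 40 °C
Reagents that add atoms: (E)-3-iodo-1-(methoxymethoxy)but-2-ene 32, I/C(C)=C/COCOC; zinc, [Zn] (in intermediate 33 only)
Why: Negishi sp3–sp2 cross-coupling: zinc insertion into the primary C–I bond gives an alkylzinc iodide that tolerates the ketones and the ester, and palladium-catalysed coupling with the alkenyl iodide forms C12–C13 with retention of the (E) geometry.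

Step 24
Reactants: 34 [(1S,5S)-7-(methoxymethoxy)-5-[(3E)-5-(methoxymethoxy)-3-methylpent-3-en-1-yl]-1,5,6-trimethyl-2,8-dioxo-1,2,3,4,5,8-hexahydronaphthalen-1-yl]methyl acetate
Product: 35 [(1S,5S)-7-hydroxy-5-[(3E)-5-hydroxy-3-methylpent-3-en-1-yl]-1,5,6-trimethyl-2,8-dioxo-1,2,3,4,5,8-hexahydronaphthalen-1-yl]methyl acetate (target)
Conditions: TMSOTf (4 equiv), 2,2'-bipyridyl (6 equiv), CH2Cl2, 0 °C → rt; then H2O
Reagents that add atoms: none
Why: Lewis-acid-mediated MOM ether cleavage at the acetal carbon under base-buffered conditions should free the C7 enol and the C15 allylic alcohol without ionising the allylic C–O bond or touching the acetate.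

**Compound list**

1 | 2,3-dimethylphenol | Cc1cccc(O)c1C | starting material
2 | 1-(methoxymethoxy)-2,3-dimethylbenzene | COCOc1cccc(C)c1C | intermediate
3 | [2-(methoxymethoxy)-3,4-dimethylphenyl]lithium | [Li]c1ccc(C)c(C)c1OCOC | intermediate (not isolated)
4 | dimethyl [2-(methoxymethoxy)-3,4-dimethylphenyl]boronate | COCOc1c(C)c(C)ccc1B(OC)OC | intermediate (not isolated)
5 | 2-(methoxymethoxy)-3,4-dimethylphenol | COCOc1c(O)ccc(C)c1C | intermediate
6 | 6-bromo-2-(methoxymethoxy)-3,4-dimethylphenol | COCOc1c(O)c(Br)cc(C)c1C | intermediate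
7 | tert-butyl[6-bromo-2-(methoxymethoxy)-3,4-dimethylphenoxy]dimethylsilane | COCOc1c(O[Si](C)(C)C(C)(C)C)c(Br)cc(C)c1C | intermediate
8 | tert-butyl[6-bromo-5-iodo-2-(methoxymethoxy)-3,4-dimethylphenoxy]dimethylsilane | COCOc1c(O[Si](C)(C)C(C)(C)C)c(Br)c(I)c(C)c1C | intermediate
9 | pent-1-en-3-ol | CCC(O)C=C | starting material
10 | 1-{2-bromo-3-[(tert-butyldimethylsilyl)oxy]-4-(methoxymethoxy)-5,6-dimethylphenyl}pentan-3-one | CCC(=O)CCc1c(Br)c(O[Si](C)(C)C(C)(C)C)c(OCOC)c(C)c1C | intermediate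
11 | rac-8-[(tert-butyldimethylsilyl)oxy]-7-(methoxymethoxy)-1,5,6-trimethyl-3,4-dihydronaphthalen-2(1H)-one | CC1C(=O)CCc2c(C)c(C)c(OCOC)c(O[Si](C)(C)C(C)(C)C)c12 | intermediate
12 | sodium 8-[(tert-butyldimethylsilyl)oxy]-7-(methoxymethoxy)-1,5,6-trimethyl-3,4-dihydronaphthalen-2-olate | [Na+].CC1=C([O-])CCc2c(C)c(C)c(OCOC)c(O[Si](C)(C)C(C)(C)C)c12 | intermediate (not isolated)
13 | 8-[(tert-butyldimethylsilyl)oxy]-7-(methoxymethoxy)-1,5,6-trimethyl-2-[(trimethylsilyl)oxy]-3,4-dihydronaphthalene | CC1=C(O[Si](C)(C)C)CCc2c(C)c(C)c(OCOC)c(O[Si](C)(C)C(C)(C)C)c12 | intermediate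
14 | (S)-8-[(tert-butyldimethylsilyl)oxy]-1-(hydroxymethyl)-7-(methoxymethoxy)-1,5,6-trimethyl-3,4-dihydronaphthalen-2(1H)-one | OC[C@@]1(C)C(=O)CCc2c(C)c(C)c(OCOC)c(O[Si](C)(C)C(C)(C)C)c12 | intermediate
15 | (1S,2R)-8-[(tert-butyldimethylsilyl)oxy]-1-(hydroxymethyl)-7-(methoxymethoxy)-1,5,6-trimethyl-1,2,3,4-tetrahydronaphthalen-2-ol | OC[C@@]1(C)[C@H](O)CCc2c(C)c(C)c(OCOC)c(O[Si](C)(C)C(C)(C)C)c12 | intermediate
16 | {(1S,2R)-8-[(tert-butyldimethylsilyl)oxy]-2-hydroxy-7-(methoxymethoxy)-1,5,6-trimethyl-1,2,3,4-tetrahydronaphthalen-1-yl}methyl acetate | CC(=O)OC[C@@]1(C)[C@H](O)CCc2c(C)c(C)c(OCOC)c(O[Si](C)(C)C(C)(C)C)c12 | intermediate (not isolated)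
17 | {(1S,2R)-8-[(tert-butyldimethylsilyl)oxy]-7-(methoxymethoxy)-1,5,6-trimethyl-2-[(triethylsilyl)oxy]-1,2,3,4-tetrahydronaphthalen-1-yl}methyl acetate | CC(=O)OC[C@@]1(C)[C@H](O[Si](CC)(CC)CC)CCc2c(C)c(C)c(OCOC)c(O[Si](C)(C)C(C)(C)C)c12 | intermediate
18 | {(1S,2R)-8-[(tert-butyldimethylsilyl)oxy]-7-(methoxymethoxy)-1,5,6-trimethyl-4-oxo-2-[(triethylsilyl)oxy]-1,2,3,4-tetrahydronaphthalen-1-yl}methyl acetate | CC(=O)OC[C@@]1(C)[C@H](O[Si](CC)(CC)CC)CC(=O)c2c(C)c(C)c(OCOC)c(O[Si](C)(C)C(C)(C)C)c12 | intermediate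
19 | {(1S,2R,4S)-8-[(tert-butyldimethylsilyl)oxy]-4-hydroxy-7-(methoxymethoxy)-1,5,6-trimethyl-2-[(triethylsilyl)oxy]-1,2,3,4-tetrahydronaphthalen-1-yl}methyl acetate | CC(=O)OC[C@@]1(C)[C@H](O[Si](CC)(CC)CC)C[C@H](O)c2c(C)c(C)c(OCOC)c(O[Si](C)(C)C(C)(C)C)c12 | intermediate
20 | bromoacetyl bromide | BrCC(Br)=O | starting material
21 | {(1S,2R,4S)-4-(2-bromoacetoxy)-8-[(tert-butyldimethylsilyl)oxy]-7-(methoxymethoxy)-1,5,6-trimethyl-2-[(triethylsilyl)oxy]-1,2,3,4-tetrahydronaphthalen-1-yl}methyl acetate (key-step precursor; C1 (S), C3 (R), C4 (S)) | CC(=O)OC[C@@]1(C)[C@H](O[Si](CC)(CC)CC)C[C@H](OC(=O)CBr)c2c(C)c(C)c(OCOC)c(O[Si](C)(C)C(C)(C)C)c12 | intermediate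
22 | cesium phenoxide of 21 (silyl group removed from the C6 oxygen) | [Cs+].CC(=O)OC[C@@]1(C)[C@H](O[Si](CC)(CC)CC)C[C@H](OC(=O)CBr)c2c(C)c(C)c(OCOC)c([O-])c12 | intermediate (not isolated)
23 | (1S,3R,4S,9S)-lactone dienone (key-step product): δ-lactone C9–C11H2–C12(=O)–O–C1 across C10, ring B 7-(methoxymethoxy)-8,9-dimethylcyclohexa-2,5-dien-6-one, C3 OSiEt3, C4 CH3 and CH2OAc | CC(=O)OC[C@@]1(C)[C@H](O[Si](CC)(CC)CC)C[C@@H]2OC(=O)C[C@@]3(C)C2=C1C(=O)C(OCOC)=C3C | intermediate
24 | [(1S,2R,5S)-1-(acetoxymethyl)-7-(methoxymethoxy)-1,5,6-trimethyl-8-oxo-2-[(triethylsilyl)oxy]-1,2,3,4,5,8-hexahydronaphthalen-5-yl]acetic acid | CC(=O)OC[C@@]1(C)[C@H](O[Si](CC)(CC)CC)CCC2=C1C(=O)C(OCOC)=C(C)[C@@]2(C)CC(=O)O | intermediate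
25 | [(1S,2R,5S)-5-(2-hydroxyethyl)-7-(methoxymethoxy)-1,5,6-trimethyl-8-oxo-2-[(triethylsilyl)oxy]-1,2,3,4,5,8-hexahydronaphthalen-1-yl]methyl acetate | CC(=O)OC[C@@]1(C)[C@H](O[Si](CC)(CC)CC)CCC2=C1C(=O)C(OCOC)=C(C)[C@@]2(C)CCO | intermediate
26 | [(1S,2R,5S)-5-(2-iodoethyl)-7-(methoxymethoxy)-1,5,6-trimethyl-8-oxo-2-[(triethylsilyl)oxy]-1,2,3,4,5,8-hexahydronaphthalen-1-yl]methyl acetate | CC(=O)OC[C@@]1(C)[C@H](O[Si](CC)(CC)CC)CCC2=C1C(=O)C(OCOC)=C(C)[C@@]2(C)CCI | intermediate
27 | [(1S,2R,5S)-2-hydroxy-5-(2-iodoethyl)-7-(methoxymethoxy)-1,5,6-trimethyl-8-oxo-1,2,3,4,5,8-hexahydronaphthalen-1-yl]methyl acetate | CC(=O)OC[C@@]1(C)[C@H](O)CCC2=C1C(=O)C(OCOC)=C(C)[C@@]2(C)CCI | intermediate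
28 | [(1S,5S)-5-(2-iodoethyl)-7-(methoxymethoxy)-1,5,6-trimethyl-2,8-dioxo-1,2,3,4,5,8-hexahydronaphthalen-1-yl]methyl acetate | CC(=O)OC[C@@]1(C)C(=O)CCC2=C1C(=O)C(OCOC)=C(C)[C@@]2(C)CCI | intermediate
29 | but-2-yn-1-ol | CC#CCO | starting material
30 | 1-(methoxymethoxy)but-2-yne | CC#CCOCOC | intermediate
31 | chlorobis(cyclopentadienyl)[(E)-4-(methoxymethoxy)but-2-en-2-yl]zirconium | C/C(=C\COCOC)[Zr](Cl)(C1C=CC=C1)C1C=CC=C1 | intermediate (not isolated)
32 | (E)-3-iodo-1-(methoxymethoxy)but-2-ene | I/C(C)=C/COCOC | intermediate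
33 | alkylzinc iodide from 28 (C12–ZnI) | CC(=O)OC[C@@]1(C)C(=O)CCC2=C1C(=O)C(OCOC)=C(C)[C@@]2(C)CC[Zn]I | intermediate (not isolated)
34 | [(1S,5S)-7-(methoxymethoxy)-5-[(3E)-5-(methoxymethoxy)-3-methylpent-3-en-1-yl]-1,5,6-trimethyl-2,8-dioxo-1,2,3,4,5,8-hexahydronaphthalen-1-yl]methyl acetate | CC(=O)OC[C@@]1(C)C(=O)CCC2=C1C(=O)C(OCOC)=C(C)[C@@]2(C)CC/C(C)=C/COCOC | intermediate
35 | [(1S,5S)-7-hydroxy-5-[(3E)-5-hydroxy-3-methylpent-3-en-1-yl]-1,5,6-trimethyl-2,8-dioxo-1,2,3,4,5,8-hexahydronaphthalen-1-yl]methyl acetate (C4 (S), C9 (S)) | CC(=O)OC[C@@]1(C)C(=O)CCC2=C1C(=O)C(O)=C(C)[C@@]2(C)CC/C(C)=C/CO | target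

**Step count**

Total: 24 steps. Longest linear sequence: 22 steps (steps 1–20, 23 and 24); steps 21 and 22 make the side-chain fragment.

**Steps most likely to fail**

1. Step 15 (proposed new method). The ring closure may be too slow, because the ester must reach its s-cis rotamer and C9 is crowded. Intermolecular O-alkylation, fluoride or phenoxide attack on the ester groups, or closure at C5 could then take over. Fallback, from 17 back to 25: CsF in DMF with allyl bromide should convert the aryl silyl ether directly into the C6 allyl ether F1. Heating (N,N-diethylaniline, about 180 °C) should move the allyl group by two consecutive [3,3] shifts (aromatic Claisen to an ortho carbon, then Cope) onto the methyl-bearing para carbon, giving the 9-allyl dienone F2. OsO4/NaIO4 should cleave the terminal alkene to the C12 aldehyde F3, and NaBH4 at −78 °C should reduce the aldehyde in preference to the hindered dienone, arriving at alcohol 25. This uses only established phenol chemistry and bypasses steps 12 to 17. The face of C9 would then rest on substrate control alone, so the diastereomeric purity of F2 would have to be secured by chromatography.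

2. Step 9. Enantiofacial discrimination may be poor on a tetrasubstituted, peri-hindered benzylic silyl enol ether, or the enol ether may hydrolyse before C–C bond formation. Fallback, from 11 back to 14: NaH and allyl chloroformate should give the allyl enol carbonate F4. Pd2(dba)3 with an enantiopure N,N'-(cyclohexane-1,2-diyl)bis[2-(diphenylphosphino)benzamide] ligand should effect decarboxylative asymmetric allylic alkylation to the (R)-1-allyl ketone F5. RuHCl(CO)(PPh3)3 should move the double bond inward to the (E)-propenyl ketone F6, and OsO4/NaIO4 should cleave it to the keto aldehyde F7. NaBH(OAc)3 should then reduce only the aldehyde, giving 14.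

3. Step 12. Hydrogen abstraction may occur at the aryl methyl groups or the MOM methylene, or the electron-rich ring may be oxidised, instead of clean ketone formation at C1. Fallback, from 17 back to 18: DDQ dehydrogenation (hydride loss at C1, proton loss at C2) should give the 1,2-dihydronaphthalene F8. Mukaiyama hydration (Co(acac)2, PhSiH3, O2) should place the hydroxyl on the benzylic carbon through the benzylic radical, giving the alcohol F9 as a mixture of C1 epimers. Dess–Martin oxidation of that mixture converges on ketone 18.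

**Further compounds**

F1 | step 15 | {(1S,2R)-8-(allyloxy)-7-(methoxymethoxy)-1,5,6-trimethyl-2-[(triethylsilyl)oxy]-1,2,3,4-tetrahydronaphthalen-1-yl}methyl acetate | CC(=O)OC[C@@]1(C)[C@H](O[Si](CC)(CC)CC)CCc2c(C)c(C)c(OCOC)c(OCC=C)c12
F2 | step 15 | [(1S,2R,5S)-5-allyl-7-(methoxymethoxy)-1,5,6-trimethyl-8-oxo-2-[(triethylsilyl)oxy]-1,2,3,4,5,8-hexahydronaphthalen-1-yl]methyl acetate | CC(=O)OC[C@@]1(C)[C@H](O[Si](CC)(CC)CC)CCC2=C1C(=O)C(OCOC)=C(C)[C@@]2(C)CC=C
F3 | step 15 | [(1S,2R,5S)-7-(methoxymethoxy)-1,5,6-trimethyl-8-oxo-5-(2-oxoethyl)-2-[(triethylsilyl)oxy]-1,2,3,4,5,8-hexahydronaphthalen-1-yl]methyl acetate | CC(=O)OC[C@@]1(C)[C@H](O[Si](CC)(CC)CC)CCC2=C1C(=O)C(OCOC)=C(C)[C@@]2(C)CC=O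
F4 | step 9 | allyl 8-[(tert-butyldimethylsilyl)oxy]-7-(methoxymethoxy)-1,5,6-trimethyl-3,4-dihydronaphthalen-2-yl carbonate | CC1=C(OC(=O)OCC=C)CCc2c(C)c(C)c(OCOC)c(O[Si](C)(C)C(C)(C)C)c12
F5 | step 9 | (R)-1-allyl-8-[(tert-butyldimethylsilyl)oxy]-7-(methoxymethoxy)-1,5,6-trimethyl-3,4-dihydronaphthalen-2(1H)-one | C=CC[C@@]1(C)C(=O)CCc2c(C)c(C)c(OCOC)c(O[Si](C)(C)C(C)(C)C)c12
F6 | step 9 | (R)-8-[(tert-butyldimethylsilyl)oxy]-7-(methoxymethoxy)-1,5,6-trimethyl-1-[(E)-prop-1-en-1-yl]-3,4-dihydronaphthalen-2(1H)-one | C/C=C/[C@@]1(C)C(=O)CCc2c(C)c(C)c(OCOC)c(O[Si](C)(C)C(C)(C)C)c12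
F7 | step 9 | (S)-8-[(tert-butyldimethylsilyl)oxy]-7-(methoxymethoxy)-1,5,6-trimethyl-2-oxo-1,2,3,4-tetrahydronaphthalene-1-carbaldehyde | O=C[C@@]1(C)C(=O)CCc2c(C)c(C)c(OCOC)c(O[Si](C)(C)C(C)(C)C)c12
F8 | step 12 | {(1S,2R)-8-[(tert-butyldimethylsilyl)oxy]-7-(methoxymethoxy)-1,5,6-trimethyl-2-[(triethylsilyl)oxy]-1,2-dihydronaphthalen-1-yl}methyl acetate | CC(=O)OC[C@@]1(C)[C@H](O[Si](CC)(CC)CC)C=Cc2c(C)c(C)c(OCOC)c(O[Si](C)(C)C(C)(C)C)c12
F9 | step 12 | {(1S,2R)-8-[(tert-butyldimethylsilyl)oxy]-4-hydroxy-7-(methoxymethoxy)-1,5,6-trimethyl-2-[(triethylsilyl)oxy]-1,2,3,4-tetrahydronaphthalen-1-yl}methyl acetate, both epimers at the carbinol carbon | CC(=O)OC[C@@]1(C)[C@H](O[Si](CC)(CC)CC)CC(O)c2c(C)c(C)c(OCOC)c(O[Si](C)(C)C(C)(C)C)c12
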